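**Strategy.** The flavanone ring C is disconnected at O1–C2, which lies β to the C4 carbonyl. The ring is closed by a catalytic asymmetric 6-endo oxa-Michael addition of the single free ring-A phenol onto a chalcone-type alkene that carries a removable tert-butyl ester at C3. In one pot the key step closes ring C, sets the 2S centre under cinchona-thiourea control and expels the activating ester as isobutene and CO2. Its precursor is an open-chain alkylidene β-ketoester, assembled by Knoevenagel condensation from a ring-A β-ketoester and a biaryl aldehyde. The aldehyde comes from Suzuki coupling of a 6-iodoluteolin ether with a 5-borylated protocatechualdehyde ether. Benzyl ethers are removed last by hydrogenolysis.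

Key step: step 9

Remark 1: the quinidine-derived thiourea is assumed to deliver the 2S series; if a trial cyclisation shows the opposite sense, the quinine-derived pseudo-enantiomer replaces it with no other change.
Remark 2: the biaryl axis (three ortho oxygens, one ortho hydrogen) carries no descriptor in the target and is treated as configurationally labile; benzylated intermediates may appear as interconverting rotamers.
Remark 3: compounds 1, 5 and 9 are taken as catalogue compounds.

Step 1
Reactants: 1 luteolin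
Product: 2 7,3',4'-tri-O-benzylluteolin (5-OH free)
Conditions: BnBr (3.3 equiv), K2CO3, DMF, rt
Reagents that add atoms: benzyl bromide, BrCc1ccccc1
Why: Williamson etherification in which the 5-OH, hydrogen-bonded to the C4 carbonyl and the least nucleophilic phenol, should stay free at room temperature with three equivalents of halide.

Step 2
Reactants: 2 7,3',4'-tri-O-benzylluteolin
Product: 3 6-iodo-7,3',4'-tri-O-benzylluteolin
Conditions: BnMe3N+ ICl2− (1.0 equiv), CaCO3, CH2Cl2–MeOH, rt
Reagents that add atoms: benzyltrimethylammonium dichloroiodate, C[N+](C)(C)Cc1ccccc1.Cl[I-]Cl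
Why: Electrophilic aromatic iodination of a phenol, which on 5-hydroxy-7-alkoxyflavones is known to go to C6 (ortho to the free 5-OH, between the two oxygens) and not to C8, with CaCO3 taking up the HCl.

Step 3
Reactants: 3 6-iodo-7,3',4'-tri-O-benzylluteolin
Product: 4 6-iodo-5,7,3',4'-tetra-O-benzylluteolin
Conditions: BnBr (2 equiv), K2CO3, Bu4NI (cat.), DMF, 70 °C
Reagents that add atoms: benzyl bromide, BrCc1ccccc1
Why: Williamson etherification under forcing conditions caps the chelated, hindered 5-OH so that the coupling partner carries no acidic proton.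

Step 4
Reactants: 5 3-bromo-4,5-dihydroxybenzaldehyde
Product: 6 3,4-bis(benzyloxy)-5-bromobenzaldehyde
Conditions: BnBr (2.3 equiv), K2CO3, DMF, 60 °C
Reagents that add atoms: benzyl bromide, BrCc1ccccc1
Why: Williamson etherification of both catechol hydroxyls, the non-enolisable aldehyde being inert to carbonate.

Step 5
Reactants: 6 3,4-bis(benzyloxy)-5-bromobenzaldehyde
Product: 7 3,4-bis(benzyloxy)-5-(pinacolboryl)benzaldehyde
Conditions: B2pin2, Pd(dppf)Cl2 (5 mol %), KOAc, 1,4-dioxane, 85 °C
Reagents that add atoms: bis(pinacolato)diboron, CC1(C)OB(OC1(C)C)B1OC(C)(C)C(C)(C)O1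
Why: Miyaura borylation of the aryl bromide, in which the weak acetate base should prevent Suzuki homocoupling and the aldehyde is tolerated.

Step 6
Reactants: 4 6-iodo-5,7,3',4'-tetra-O-benzylluteolin; 7 3,4-bis(benzyloxy)-5-(pinacolboryl)benzaldehyde
Product: 8 3,4-bis(benzyloxy)-5-(tetra-O-benzylluteolin-6-yl)benzaldehyde
Conditions: Pd(OAc)2 (5 mol %), SPhos (10 mol %), K3PO4, toluene–H2O (10:1), 90 °C
Reagents that add atoms: none
Why: Suzuki–Miyaura coupling with a dialkylbiarylphosphine suited to tri-ortho-substituted biaryls, the doubly flanked partner being the iodide (fast oxidative addition) and the less hindered partner the boronate.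

Step 7
Reactants: 9 1-[2,4-bis(benzyloxy)-6-hydroxyphenyl]ethan-1-one
Product: 10 tert-butyl 3-[2,4-bis(benzyloxy)-6-hydroxyphenyl]-3-oxopropanoate
Conditions: LiHMDS (3.2 equiv), THF, −78 °C; Boc2O (1.1 equiv), −78 to 0 °C; AcOH quench
Reagents that add atoms: di-tert-butyl dicarbonate, CC(C)(C)OC(=O)OC(=O)OC(C)(C)C
Why: Claisen-type C-acylation of the phenoxide–enolate dianion, in which the third equivalent of base deprotonates the β-ketoester formed and so favours C- over O-acylation, while the tert-butyl group slows lactonisation to a 4-hydroxycoumarin.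

Step 8
Reactants: 8 3,4-bis(benzyloxy)-5-(tetra-O-benzylluteolin-6-yl)benzaldehyde; 10 tert-butyl 3-[2,4-bis(benzyloxy)-6-hydroxyphenyl]-3-oxopropanoate
Product: 11 alkylidene β-ketoester (tert-butyl 2-aroyl-3-arylprop-2-enoate, E/Z mixture)
Conditions: piperidine (20 mol %), AcOH (20 mol %), 4 Å MS, toluene, rt
Reagents that add atoms: none
Why: Knoevenagel condensation of the active methylene with an unhindered aryl aldehyde under buffered amine catalysis with water removal, conditions mild and non-polar enough that the free phenol should not cyclise prematurely.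

Step 9
Reactants: 11 alkylidene β-ketoester
Product: 13 (2S)-octa-O-benzyl flavanone–flavone dimer, via cyclised 3-tert-butoxycarbonyl flavanone 12 (not isolated)
Conditions: 3,5-bis(trifluoromethyl)phenyl thiourea of 9-amino-9-deoxy-epi-quinidine (10 mol %), toluene, −25 °C; then TsOH·H2O (1 equiv), 80 °C
Reagents that add atoms: none
Why: The quinuclidine nitrogen of the catalyst engages the lone free 2'-phenol of ring A while the thiourea N–H pair binds the 1,3-dicarbonyl of the alkylidene, so the phenol oxygen adds to the activated β-carbon in a 6-endo-trig oxa-Michael closure that forms O1–C2 and completes ring C. The closest known reaction is the bifunctional cinchona-thiourea cyclisation of alkylidene β-ketoesters to 3-carboxyflavanones with one-pot decarboxylation. C2 is the only new stereocentre that persists, and it is set by catalyst control of the alkene face presented to the tethered phenol inside the hydrogen-bonded complex. The tert-butyl ester raises the electrophilicity of the enone and gives the catalyst its two-point handle; TsOH then cleaves it as isobutene and the β-keto acid loses CO2, which erases C3. The C2 configuration should survive because the acidic medium does not form the phenoxide needed for retro-oxa-Michael opening. Chemoselectivity rests on the substrate: the second ortho oxygen of ring A is benzylated so only one phenol can close, low temperature and toluene suppress the uncatalysed background, and the flavone enone of the luteolin unit is a vinylogous ester too unreactive to compete.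

Step 10
Reactants: 13 (2S)-octa-O-benzyl flavanone–flavone dimer
Product: 14 target biflavonoid
Conditions: H2 (1 atm), 10 % Pd/C, THF–MeOH, rt; filtration and neutral to slightly acidic work-up
Reagents that add atoms: none
Why: Hydrogenolysis of the eight aryl benzyl ethers under neutral conditions should leave the flavone alkene, both carbonyls and the base-labile C2 centre untouched.

**Compound list**

1 | luteolin, 2-(3,4-dihydroxyphenyl)-5,7-dihydroxy-4H-chromen-4-one | O=c1cc(-c2ccc(O)c(O)c2)oc2cc(O)cc(O)c12 | starting material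
2 | 7-(benzyloxy)-2-[3,4-bis(benzyloxy)phenyl]-5-hydroxy-4H-chromen-4-one | O=c1cc(-c2ccc(OCc3ccccc3)c(OCc3ccccc3)c2)oc2cc(OCc3ccccc3)cc(O)c12 | intermediate
3 | 7-(benzyloxy)-2-[3,4-bis(benzyloxy)phenyl]-5-hydroxy-6-iodo-4H-chromen-4-one | O=c1cc(-c2ccc(OCc3ccccc3)c(OCc3ccccc3)c2)oc2cc(OCc3ccccc3)c(I)c(O)c12 | intermediate
4 | 5,7-bis(benzyloxy)-2-[3,4-bis(benzyloxy)phenyl]-6-iodo-4H-chromen-4-one | O=c1cc(-c2ccc(OCc3ccccc3)c(OCc3ccccc3)c2)oc2cc(OCc3ccccc3)c(I)c(OCc3ccccc3)c12 | intermediate
5 | 3-bromo-4,5-dihydroxybenzaldehyde | O=Cc1cc(O)c(O)c(Br)c1 | starting material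
6 | 3,4-bis(benzyloxy)-5-bromobenzaldehyde | O=Cc1cc(OCc2ccccc2)c(OCc2ccccc2)c(Br)c1 | intermediate
7 | 3,4-bis(benzyloxy)-5-(4,4,5,5-tetramethyl-1,3,2-dioxaborolan-2-yl)benzaldehyde | O=Cc1cc(OCc2ccccc2)c(OCc2ccccc2)c(B2OC(C)(C)C(C)(C)O2)c1 | intermediate
8 | 3,4-bis(benzyloxy)-5-{5,7-bis(benzyloxy)-2-[3,4-bis(benzyloxy)phenyl]-4-oxo-4H-chromen-6-yl}benzaldehyde | O=Cc1cc(OCc2ccccc2)c(OCc2ccccc2)c(-c2c(OCc3ccccc3)cc3oc(-c4ccc(OCc5ccccc5)c(OCc5ccccc5)c4)cc(=O)c3c2OCc2ccccc2)c1 | intermediate
9 | 1-[2,4-bis(benzyloxy)-6-hydroxyphenyl]ethan-1-one | CC(=O)c1c(O)cc(OCc2ccccc2)cc1OCc1ccccc1 | starting material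
10 | tert-butyl 3-[2,4-bis(benzyloxy)-6-hydroxyphenyl]-3-oxopropanoate | CC(C)(C)OC(=O)CC(=O)c1c(O)cc(OCc2ccccc2)cc1OCc1ccccc1 | intermediate
11 | tert-butyl 2-[2,4-bis(benzyloxy)-6-hydroxybenzoyl]-3-[3,4-bis(benzyloxy)-5-{5,7-bis(benzyloxy)-2-[3,4-bis(benzyloxy)phenyl]-4-oxo-4H-chromen-6-yl}phenyl]prop-2-enoate, alkene geometry not controlled (E/Z mixture) | CC(C)(C)OC(=O)C(=Cc1cc(OCc2ccccc2)c(OCc2ccccc2)c(-c2c(OCc3ccccc3)cc3oc(-c4ccc(OCc5ccccc5)c(OCc5ccccc5)c4)cc(=O)c3c2OCc2ccccc2)c1)C(=O)c1c(O)cc(OCc2ccccc2)cc1OCc1ccccc1 | intermediate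
12 | tert-butyl (2S)-5,7-bis(benzyloxy)-2-[3,4-bis(benzyloxy)-5-{5,7-bis(benzyloxy)-2-[3,4-bis(benzyloxy)phenyl]-4-oxo-4H-chromen-6-yl}phenyl]-4-oxochromane-3-carboxylate, C3 epimers and enol form, not isolated | O=C1C(C(=O)OC(C)(C)C)[C@@H](c2cc(OCc3ccccc3)c(OCc3ccccc3)c(-c3c(OCc4ccccc4)cc4oc(-c5ccc(OCc6ccccc6)c(OCc6ccccc6)c5)cc(=O)c4c3OCc3ccccc3)c2)Oc2cc(OCc3ccccc3)cc(OCc3ccccc3)c21 | intermediate
13 | (2S)-5,7-bis(benzyloxy)-2-[3,4-bis(benzyloxy)-5-{5,7-bis(benzyloxy)-2-[3,4-bis(benzyloxy)phenyl]-4-oxo-4H-chromen-6-yl}phenyl]chroman-4-one | O=C1C[C@@H](c2cc(OCc3ccccc3)c(OCc3ccccc3)c(-c3c(OCc4ccccc4)cc4oc(-c5ccc(OCc6ccccc6)c(OCc6ccccc6)c5)cc(=O)c4c3OCc3ccccc3)c2)Oc2cc(OCc3ccccc3)cc(OCc3ccccc3)c21 | intermediate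
14 | (2S)-2-{3,4-dihydroxy-5-[2-(3,4-dihydroxyphenyl)-5,7-dihydroxy-4-oxo-4H-chromen-6-yl]phenyl}-5,7-dihydroxychroman-4-one | O=C1C[C@@H](c2cc(O)c(O)c(-c3c(O)cc4oc(-c5ccc(O)c(O)c5)cc(=O)c4c3O)c2)Oc2cc(O)cc(O)c21 | target

**Step count.** Total: 10 steps. Longest linear sequence: 7 steps (1, 2, 3, 6, 8, 9, 10).

**Steps most likely to fail**

Step 9. Facial selectivity may be insufficient, an uncatalysed cyclisation may compete and give racemic material, or the C2 configuration may erode through acid-induced ring opening during the decarboxylation at 80 °C. Fallback by racemic closure and resolution, setting out from aldehyde 8 and acetophenone 9: Claisen–Schmidt condensation (KOH, EtOH–THF, rt) should give the (E)-2'-hydroxychalcone F1. NaOAc in refluxing EtOH–THF should then close the same O1–C2 bond without stereocontrol to the racemic flavanone F2. Preparative chromatography on a chiral stationary phase (amylose tris(3,5-dimethylphenylcarbamate), supercritical CO2–alcohol) should separate 13 from its 2R enantiomer F3, which is returned to the chalcone–flavanone equilibrium with base and recycled. The route is rejoined at 13.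

Step 6. Transmetalation onto the doubly ortho-substituted arylpalladium intermediate may be slow, so that protodeboronation of 7 and reductive deiodination of 4 overtake the coupling. Fallback by Negishi coupling with reversed polarity, setting out from iodide 4: insertion of zinc dust in the presence of LiCl (THF, 25–50 °C) should give the arylzinc iodide F4, which tolerates the flavone carbonyl. Coupling of F4 with bromide 6 (Pd(OAc)2, SPhos, THF, 50 °C) should give aldehyde 8 directly, the organozinc being inert to the aldehyde. The route is rejoined at 8 and step 5 is no longer needed.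

Step 7. O-acylation of the enolate or phenoxide, double acylation, or lactonisation on warming may divert the dianion. Fallback by intramolecular acyl transfer, setting out from acetophenone 9: Boc2O with catalytic DMAP and iPr2NEt in CH2Cl2 should give the aryl tert-butyl carbonate F5. LiHMDS (2.2 equiv, THF, −78 to −20 °C) should then trigger a Baker–Venkataraman-type O-to-C transfer of the tert-butoxycarbonyl group onto the ketone enolate, giving β-ketoester 10, where the route is rejoined.

Further compounds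
F1 | step 9 | (E)-1-[2,4-bis(benzyloxy)-6-hydroxyphenyl]-3-[3,4-bis(benzyloxy)-5-{5,7-bis(benzyloxy)-2-[3,4-bis(benzyloxy)phenyl]-4-oxo-4H-chromen-6-yl}phenyl]prop-2-en-1-one | O=C(/C=C/c1cc(OCc2ccccc2)c(OCc2ccccc2)c(-c2c(OCc3ccccc3)cc3oc(-c4ccc(OCc5ccccc5)c(OCc5ccccc5)c4)cc(=O)c3c2OCc2ccccc2)c1)c1c(O)cc(OCc2ccccc2)cc1OCc1ccccc1
F2 | step 9 | racemic 5,7-bis(benzyloxy)-2-[3,4-bis(benzyloxy)-5-{5,7-bis(benzyloxy)-2-[3,4-bis(benzyloxy)phenyl]-4-oxo-4H-chromen-6-yl}phenyl]chroman-4-one | O=C1CC(c2cc(OCc3ccccc3)c(OCc3ccccc3)c(-c3c(OCc4ccccc4)cc4oc(-c5ccc(OCc6ccccc6)c(OCc6ccccc6)c5)cc(=O)c4c3OCc3ccccc3)c2)Oc2cc(OCc3ccccc3)cc(OCc3ccccc3)c21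
F3 | step 9 | (2R)-5,7-bis(benzyloxy)-2-[3,4-bis(benzyloxy)-5-{5,7-bis(benzyloxy)-2-[3,4-bis(benzyloxy)phenyl]-4-oxo-4H-chromen-6-yl}phenyl]chroman-4-one | O=C1C[C@H](c2cc(OCc3ccccc3)c(OCc3ccccc3)c(-c3c(OCc4ccccc4)cc4oc(-c5ccc(OCc6ccccc6)c(OCc6ccccc6)c5)cc(=O)c4c3OCc3ccccc3)c2)Oc2cc(OCc3ccccc3)cc(OCc3ccccc3)c21
F4 | step 6 | {5,7-bis(benzyloxy)-2-[3,4-bis(benzyloxy)phenyl]-4-oxo-4H-chromen-6-yl}zinc iodide | O=c1cc(-c2ccc(OCc3ccccc3)c(OCc3ccccc3)c2)oc2cc(OCc3ccccc3)c([Zn]I)c(OCc3ccccc3)c12
F5 | step 7 | 2-acetyl-3,5-bis(benzyloxy)phenyl tert-butyl carbonate | CC(=O)c1c(OC(=O)OC(C)(C)C)cc(OCc2ccccc2)cc1OCc1ccccc1
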